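**Plan**

- The target is 6,8-diprenylquercetin (flavone numbering: ring A = C4a–C8a, ring B = catechol, ring C = pyranone); it is achiral.
- Retrosynthesis: ring C is cut at O1–C2 (cyclodehydration), C3–C4 (aldol, then oxidation) and C4–C4a (ortho-formylation). Ring A is then cut at C8–C8a, C6–C7 and C4a–C8a into a 3-methoxy-2-prenylcyclobutenone and a prenyl-substituted siloxyalkyne.
- Enabling feature: ring A carries oxygen on C5, C7 and C8a alternating with carbon on C6, C8 and C4a. An alkoxycyclobutenone plus a siloxyalkyne gives exactly this pattern, with the three oxygens differentiated (OMe at C5, OSi at C7, free OH at C8a).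
- Forward: ring A is built first by benzannulation; C4 is added by formylation; ring B arrives intact in an α-oxygenated acetophenone by aldol addition; ring C is closed by acid; the methyl and silyl ethers are removed last.
- O5 is carried as a methyl ether so that the final dealkylation can use chelation to the C4 carbonyl (MgI2), which should spare the prenyl groups.
- Stereochemistry: none in the target; the transient stereocentres are racemic and are destroyed later.

Key step: step 6

Assumption: compounds 1, 2, 5, 9 and 21 are taken as purchasable.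

**Route**

Step 1
Reactants: 1 2-chloro-1,1-dimethoxyethane; 2 1-bromo-3-methylbut-2-ene (prenyl bromide)
Product: 4 1-methoxy-5-methylhex-4-en-1-yne, via lithium methoxyacetylide 3 (not isolated)
Conditions: LiNEt2 (3 equiv), THF, 0 °C; then 2, DMPU, −20 °C to rt
Reagents that add atoms: none
Why: Three equivalents of amide base convert the chloroacetal by two eliminations and one deprotonation into acetylide 3, whose SN2 alkylation at the primary carbon of the allylic bromide (acetylide alkylation) should give the ynol ether.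

Step 2
Reactants: 4 1-methoxy-5-methylhex-4-en-1-yne; 5 trichloroacetyl chloride
Product: 7 4,4-dichloro-3-methoxy-2-(3-methylbut-2-en-1-yl)cyclobut-2-en-1-one, via dichloroketene 6 (not isolated)
Conditions: Zn–Cu couple, 5 (1.1 equiv, slow addition), Et2O–DME, 0 °C to rt
Reagents that add atoms: none
Why: Dichloroketene from zinc dechlorination of 5 should undergo ketene–alkyne [2+2] cycloaddition with the strongly nucleophilic ynol ether far faster than with the trisubstituted alkene, and the polarisation of both partners joins the ketene carbonyl carbon to the prenyl-bearing alkyne carbon, placing methoxy at C3 and both chlorines at C4.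

Step 3
Reactants: 7 4,4-dichloro-3-methoxy-2-(3-methylbut-2-en-1-yl)cyclobut-2-en-1-one
Product: 8 3-methoxy-2-(3-methylbut-2-en-1-yl)cyclobut-2-en-1-one
Conditions: Zn dust, AcOH, TMEDA, MeOH, 0 °C to rt
Reagents that add atoms: none
Why: Zinc in buffered acetic acid removes both chlorines of the α,α-dichloroketone through zinc enolates (reductive dehalogenation), and methanol as solvent makes any alkoxy exchange at the vinylogous ester degenerate.

Step 4
Reactants: 9 4-methylpent-3-enoic acid
Product: 10 ethyl 4-methylpent-3-enoate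
Conditions: EtI, K2CO3, DMF, rt
Reagents that add atoms: iodoethane, CCI
Why: Carboxylate O-alkylation under basic conditions should give the ester without the acid catalysis that would lactonise this β,γ-unsaturated acid.

Step 5
Reactants: 10 ethyl 4-methylpent-3-enoate
Product: 13 triisopropyl[(5-methylhex-4-en-1-yn-1-yl)oxy]silane, via lithium dibromoenolate 11 (not isolated), via lithium ynolate 12 (not isolated)
Conditions: CH2Br2, lithium 2,2,6,6-tetramethylpiperidide, THF, −78 °C; LiN(SiMe3)2; n-BuLi, −78 to 0 °C; i-Pr3SiCl, −78 °C to rt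
Reagents that add atoms: dibromomethane, BrCBr; chlorotri(propan-2-yl)silane, CC(C)[Si](Cl)(C(C)C)C(C)C
Why: In the Kowalski ynolate homologation LiCHBr2 adds to the ester, the dibromoketone enolate 11 undergoes bromine–lithium exchange and 1,2-shift to ynolate 12, and the bulky chlorosilane should silylate 12 on oxygen.

Step 6
Reactants: 8 3-methoxy-2-(3-methylbut-2-en-1-yl)cyclobut-2-en-1-one; 13 triisopropyl[(5-methylhex-4-en-1-yn-1-yl)oxy]silane
Product: 18 5-methoxy-2,4-bis(3-methylbut-2-en-1-yl)-3-[(triisopropylsilyl)oxy]phenol, via vinylketene 14 (not isolated), via vinylcyclobutenone 15 (not isolated), via dienylketene 16 (not isolated), via cyclohexadienone 17 (not isolated)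
Conditions: 13 (1.2 equiv), PhMe, 110 °C, sealed tube
Reagents that add atoms: none
Why: Heating should open 8 by 4π electrocyclic cleavage of its C1–C4 bond to the (1-methoxyvinyl)ketene 14, which adds to the siloxyalkyne in a ketene–alkyne [2+2] to give 15; a second 4π opening gives dienylketene 16, and 6π electrocyclisation followed by tautomerisation of 17 gives the phenol. The closest known reaction is the thermal cyclobutenone–siloxyalkyne benzannulation (Danheiser benzannulation) that gives mono-silylated resorcinols; the methoxy group on the cyclobutenone extends it to a differentiated phloroglucinol, and this donor is expected to slow the first ring opening, hence the temperature. Ring A is closed by the 6π electrocyclisation, which forms C4a–C8a after the cycloaddition has formed C8–C8a and C6–C7. No stereocentre remains in the product; the quaternary carbon of 15 is transient and racemic. The step needs regiocontrol in the [2+2], which the polarisation of the siloxyalkyne secures: its prenyl-bearing carbon is the nucleophilic one and bonds to the ketene carbonyl carbon, so both prenyl groups end up between oxygens and the free hydroxyl lies next to the only ring C–H. Only the isomer of 16 with ketene and methoxyvinyl cis can close, and the other isomer should return to 15 by reversible ring closure.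

Step 7
Reactants: 18 5-methoxy-2,4-bis(3-methylbut-2-en-1-yl)-3-[(triisopropylsilyl)oxy]phenol
Product: 19 2-hydroxy-6-methoxy-3,5-bis(3-methylbut-2-en-1-yl)-4-[(triisopropylsilyl)oxy]benzaldehyde
Conditions: MgCl2, Et3N, (CH2O)n, MeCN, 80 °C
Reagents that add atoms: paraformaldehyde (formaldehyde units), C=O
Why: Casnati–Skattebøl ortho-formylation proceeds through the magnesium phenoxide, which delivers formaldehyde to the only unsubstituted ring carbon (ortho to the free hydroxyl) and is oxidised to the aldehyde by a second formaldehyde, under basic conditions that spare the silyl ether and the prenyl groups.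

Step 8
Reactants: 19 2-hydroxy-6-methoxy-3,5-bis(3-methylbut-2-en-1-yl)-4-[(triisopropylsilyl)oxy]benzaldehyde
Product: 20 2-methoxy-6-(methoxymethoxy)-3,5-bis(3-methylbut-2-en-1-yl)-4-[(triisopropylsilyl)oxy]benzaldehyde
Conditions: NaH, MOMCl, DMF, 0 °C
Reagents that add atoms: chloromethyl methyl ether, COCCl
Why: Williamson-type alkylation of the sodium phenoxide caps the chelated phenol, which raises the electrophilicity of the aldehyde for the aldol step and shields the electron-rich phenol from the later oxidant.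

Step 9
Reactants: 21 2-chloro-1-(3,4-dihydroxyphenyl)ethan-1-one
Product: 23 1-(3,4-dihydroxyphenyl)-2-hydroxyethan-1-one, via phenacyl formate 22 (not isolated)
Conditions: HCO2Na, EtOH/H2O, reflux
Reagents that add atoms: sodium formate, [Na+].[O-]C=O
Why: SN2 displacement of the activated phenacyl chloride by formate gives ester 22, which should be solvolysed in the aqueous ethanol to the α-hydroxy ketone (the classical formate route to phenacyl alcohols).

Step 10
Reactants: 23 1-(3,4-dihydroxyphenyl)-2-hydroxyethan-1-one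
Product: 24 1-[3,4-bis(methoxymethoxy)phenyl]-2-(methoxymethoxy)ethan-1-one
Conditions: MOMCl (excess), i-Pr2NEt, CH2Cl2, 0 °C to rt
Reagents that add atoms: chloromethyl methyl ether, COCCl
Why: Amine-mediated alkylation with chloromethyl methyl ether converts both phenols and the primary alcohol into MOM acetals, leaving the α-CH2 as the only acidic position.

Step 11
Reactants: 20 2-methoxy-6-(methoxymethoxy)-3,5-bis(3-methylbut-2-en-1-yl)-4-[(triisopropylsilyl)oxy]benzaldehyde; 24 1-[3,4-bis(methoxymethoxy)phenyl]-2-(methoxymethoxy)ethan-1-one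
Product: 26 1-[3,4-bis(methoxymethoxy)phenyl]-3-hydroxy-2-(methoxymethoxy)-3-{2-methoxy-6-(methoxymethoxy)-3,5-bis(3-methylbut-2-en-1-yl)-4-[(triisopropylsilyl)oxy]phenyl}propan-1-one (mixture of racemic diastereomers), via lithium enolate 25 (not isolated)
Conditions: 24, LiN(SiMe3)2, THF, −78 °C; then 20, −78 °C; aq. NH4Cl
Reagents that add atoms: none
Why: Kinetic deprotonation gives the chelated Z lithium enolate 25, which adds to the non-enolisable aldehyde in a crossed aldol reaction that forms C3–C4; the two new stereocentres are set without control, which is immaterial because both are removed in steps 12 and 13.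

Step 12
Reactants: 26 the aldol adduct of step 11
Product: 27 1-[3,4-bis(methoxymethoxy)phenyl]-2-(methoxymethoxy)-3-{2-methoxy-6-(methoxymethoxy)-3,5-bis(3-methylbut-2-en-1-yl)-4-[(triisopropylsilyl)oxy]phenyl}propane-1,3-dione (racemic)
Conditions: Dess–Martin periodinane, CH2Cl2, 0 °C to rt
Reagents that add atoms: none
Why: Dess–Martin oxidation should convert the hindered benzylic β-hydroxy ketone into the 1,3-diketone under near-neutral conditions to which the trisubstituted alkenes, the acetals and the silyl ether are inert.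

Step 13
Reactants: 27 the 1,3-diketone of step 12
Product: 30 2-(3,4-dihydroxyphenyl)-3-hydroxy-5-methoxy-6,8-bis(3-methylbut-2-en-1-yl)-7-[(triisopropylsilyl)oxy]-4H-chromen-4-one, via MOM-free diketone 28 (not isolated), via hemiketal 29 (not isolated)
Conditions: 3 M HCl, MeOH, 45 °C
Reagents that add atoms: none
Why: Acid-catalysed acetal solvolysis frees the four hydroxyls, and the ortho phenol then adds to the ring B carbonyl (6-exo-trig hemiketalisation) and loses water to the aromatic pyranone, the cyclodehydration that ends Baker–Venkataraman-type flavone syntheses; dilute acid in methanol is the regime in which MOM ethers of ortho-prenylphenols are usually cleaved without chroman formation.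

Step 14
Reactants: 30 2-(3,4-dihydroxyphenyl)-3-hydroxy-5-methoxy-6,8-bis(3-methylbut-2-en-1-yl)-7-[(triisopropylsilyl)oxy]-4H-chromen-4-one
Product: 31 2-(3,4-dihydroxyphenyl)-3,5-dihydroxy-6,8-bis(3-methylbut-2-en-1-yl)-7-[(triisopropylsilyl)oxy]-4H-chromen-4-one
Conditions: MgI2·OEt2 (excess), THF, 60 °C; then cold 0.5 M HCl
Reagents that add atoms: none
Why: Magnesium bridges the C4 carbonyl and O5 so that iodide should cleave only this methyl ether by SN2 attack (chelation-directed demethylation), under non-protic conditions that C-prenyl groups beside phenols are known to tolerate in 5-O-methyl flavonoids.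

Step 15
Reactants: 31 2-(3,4-dihydroxyphenyl)-3,5-dihydroxy-6,8-bis(3-methylbut-2-en-1-yl)-7-[(triisopropylsilyl)oxy]-4H-chromen-4-one
Product: 32 2-(3,4-dihydroxyphenyl)-3,5,7-trihydroxy-6,8-bis(3-methylbut-2-en-1-yl)-4H-chromen-4-one (6,8-diprenylquercetin)
Conditions: Bu4NF, AcOH, THF, 0 °C, under argon
Reagents that add atoms: none
Why: Fluoride attacks silicon and releases the C7 phenol (silyl ether cleavage), with acetic acid buffering so that the catechol and flavonol are not exposed as air-sensitive phenoxides.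

**Compound list**

1 | 2-chloro-1,1-dimethoxyethane (chloroacetaldehyde dimethyl acetal) | COC(CCl)OC | starting material
2 | 1-bromo-3-methylbut-2-ene (prenyl bromide) | CC(C)=CCBr | starting material
3 | lithium methoxyacetylide | [Li]C#COC | intermediate
4 | 1-methoxy-5-methylhex-4-en-1-yne | COC#CCC=C(C)C | intermediate
5 | trichloroacetyl chloride | O=C(Cl)C(Cl)(Cl)Cl | starting material
6 | dichloroketene | O=C=C(Cl)Cl | intermediate
7 | 4,4-dichloro-3-methoxy-2-(3-methylbut-2-en-1-yl)cyclobut-2-en-1-one | O=C1C(CC=C(C)C)=C(OC)C1(Cl)Cl | intermediate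
8 | 3-methoxy-2-(3-methylbut-2-en-1-yl)cyclobut-2-en-1-one | O=C1CC(OC)=C1CC=C(C)C | intermediate
9 | 4-methylpent-3-enoic acid | CC(C)=CCC(=O)O | starting material
10 | ethyl 4-methylpent-3-enoate | CCOC(=O)CC=C(C)C | intermediate
11 | lithium 1,1-dibromo-5-methylhexa-1,4-dien-2-olate | [Li]OC(CC=C(C)C)=C(Br)Br | intermediate
12 | lithium 5-methylhex-4-en-1-yn-1-olate (ynolate) | [Li]OC#CCC=C(C)C | intermediate
13 | triisopropyl[(5-methylhex-4-en-1-yn-1-yl)oxy]silane | CC(C)=CCC#CO[Si](C(C)C)(C(C)C)C(C)C | intermediate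
14 | 3-methoxy-2-(3-methylbut-2-en-1-yl)buta-1,3-dien-1-one, the (1-methoxyvinyl)(prenyl)ketene | C=C(OC)C(CC=C(C)C)=C=O | intermediate
15 | 4-(1-methoxyethenyl)-2,4-bis(3-methylbut-2-en-1-yl)-3-[(triisopropylsilyl)oxy]cyclobut-2-en-1-one (racemic) | O=C1C(CC=C(C)C)=C(O[Si](C(C)C)(C(C)C)C(C)C)C1(CC=C(C)C)C(=C)OC | intermediate
16 | (3E)-5-methoxy-2,4-bis(3-methylbut-2-en-1-yl)-3-[(triisopropylsilyl)oxy]hexa-1,3,5-trien-1-one (ketene and methoxyvinyl cis) | O=C=C(CC=C(C)C)/C(O[Si](C(C)C)(C(C)C)C(C)C)=C(/CC=C(C)C)C(=C)OC | intermediate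
17 | 5-methoxy-2,4-bis(3-methylbut-2-en-1-yl)-3-[(triisopropylsilyl)oxy]cyclohexa-2,4-dien-1-one | O=C1CC(OC)=C(CC=C(C)C)C(O[Si](C(C)C)(C(C)C)C(C)C)=C1CC=C(C)C | intermediate
18 | 5-methoxy-2,4-bis(3-methylbut-2-en-1-yl)-3-[(triisopropylsilyl)oxy]phenol | COc1cc(O)c(CC=C(C)C)c(O[Si](C(C)C)(C(C)C)C(C)C)c1CC=C(C)C | intermediate
19 | 2-hydroxy-6-methoxy-3,5-bis(3-methylbut-2-en-1-yl)-4-[(triisopropylsilyl)oxy]benzaldehyde | COc1c(CC=C(C)C)c(O[Si](C(C)C)(C(C)C)C(C)C)c(CC=C(C)C)c(O)c1C=O | intermediate
20 | 2-methoxy-6-(methoxymethoxy)-3,5-bis(3-methylbut-2-en-1-yl)-4-[(triisopropylsilyl)oxy]benzaldehyde | COc1c(CC=C(C)C)c(O[Si](C(C)C)(C(C)C)C(C)C)c(CC=C(C)C)c(OCOC)c1C=O | intermediate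
21 | 2-chloro-1-(3,4-dihydroxyphenyl)ethan-1-one | O=C(CCl)c1ccc(O)c(O)c1 | starting material
22 | 2-(3,4-dihydroxyphenyl)-2-oxoethyl formate | O=COCC(=O)c1ccc(O)c(O)c1 | intermediate
23 | 1-(3,4-dihydroxyphenyl)-2-hydroxyethan-1-one | OCC(=O)c1ccc(O)c(O)c1 | intermediate
24 | 1-[3,4-bis(methoxymethoxy)phenyl]-2-(methoxymethoxy)ethan-1-one | COCOCC(=O)c1ccc(OCOC)c(OCOC)c1 | intermediate
25 | lithium (Z)-1-[3,4-bis(methoxymethoxy)phenyl]-2-(methoxymethoxy)ethen-1-olate | [Li]O/C(=C\OCOC)c1ccc(OCOC)c(OCOC)c1 | intermediate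
26 | 1-[3,4-bis(methoxymethoxy)phenyl]-3-hydroxy-2-(methoxymethoxy)-3-{2-methoxy-6-(methoxymethoxy)-3,5-bis(3-methylbut-2-en-1-yl)-4-[(triisopropylsilyl)oxy]phenyl}propan-1-one (racemic diastereomers) | COc1c(CC=C(C)C)c(O[Si](C(C)C)(C(C)C)C(C)C)c(CC=C(C)C)c(OCOC)c1C(O)C(OCOC)C(=O)c1ccc(OCOC)c(OCOC)c1 | intermediate
27 | 1-[3,4-bis(methoxymethoxy)phenyl]-2-(methoxymethoxy)-3-{2-methoxy-6-(methoxymethoxy)-3,5-bis(3-methylbut-2-en-1-yl)-4-[(triisopropylsilyl)oxy]phenyl}propane-1,3-dione (racemic) | COc1c(CC=C(C)C)c(O[Si](C(C)C)(C(C)C)C(C)C)c(CC=C(C)C)c(OCOC)c1C(=O)C(OCOC)C(=O)c1ccc(OCOC)c(OCOC)c1 | intermediate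
28 | 1-(3,4-dihydroxyphenyl)-2-hydroxy-3-{2-hydroxy-6-methoxy-3,5-bis(3-methylbut-2-en-1-yl)-4-[(triisopropylsilyl)oxy]phenyl}propane-1,3-dione (racemic) | COc1c(CC=C(C)C)c(O[Si](C(C)C)(C(C)C)C(C)C)c(CC=C(C)C)c(O)c1C(=O)C(O)C(=O)c1ccc(O)c(O)c1 | intermediate
29 | 2-(3,4-dihydroxyphenyl)-2,3-dihydroxy-5-methoxy-6,8-bis(3-methylbut-2-en-1-yl)-7-[(triisopropylsilyl)oxy]chroman-4-one (racemic diastereomers) | COc1c(CC=C(C)C)c(O[Si](C(C)C)(C(C)C)C(C)C)c(CC=C(C)C)c2OC(O)(c3ccc(O)c(O)c3)C(O)C(=O)c12 | intermediate
30 | 2-(3,4-dihydroxyphenyl)-3-hydroxy-5-methoxy-6,8-bis(3-methylbut-2-en-1-yl)-7-[(triisopropylsilyl)oxy]-4H-chromen-4-one | COc1c(CC=C(C)C)c(O[Si](C(C)C)(C(C)C)C(C)C)c(CC=C(C)C)c2oc(-c3ccc(O)c(O)c3)c(O)c(=O)c12 | intermediate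
31 | 2-(3,4-dihydroxyphenyl)-3,5-dihydroxy-6,8-bis(3-methylbut-2-en-1-yl)-7-[(triisopropylsilyl)oxy]-4H-chromen-4-one | CC(C)=CCc1c(O)c2c(=O)c(O)c(-c3ccc(O)c(O)c3)oc2c(CC=C(C)C)c1O[Si](C(C)C)(C(C)C)C(C)C | intermediate
32 | 2-(3,4-dihydroxyphenyl)-3,5,7-trihydroxy-6,8-bis(3-methylbut-2-en-1-yl)-4H-chromen-4-one (6,8-diprenylquercetin) | CC(C)=CCc1c(O)c(CC=C(C)C)c2oc(-c3ccc(O)c(O)c3)c(O)c(=O)c2c1O | target

**Step count**

Total: 15 steps. Longest linear sequence: 11 steps (steps 1, 2, 3, 6, 7, 8, 11, 12, 13, 14, 15).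

**Steps most likely to fail**

1. Step 6. The donor-stabilised methoxycyclobutenone may open more slowly than the siloxyalkyne decomposes at the temperature required, so the vinylketene is never trapped productively.
 Fallback: generate the same ketene without a cyclobutenone. The fallback sets out from 2. Alkylation of methyl acetoacetate with 2 (K2CO3, acetone) should give methyl 2-acetyl-5-methylhex-4-enoate F1. Enol ether formation with trimethyl orthoformate and catalytic TsOH in MeOH should give methyl 3-methoxy-2-(3-methylbut-2-en-1-yl)but-2-enoate F2. Saponification (KOH, aqueous MeOH) should give 3-methoxy-2-(3-methylbut-2-en-1-yl)but-2-enoic acid F3, and oxalyl chloride with catalytic DMF should give 3-methoxy-2-(3-methylbut-2-en-1-yl)but-2-enoyl chloride F4. Treating F4 with Et3N in toluene at 60–80 °C in the presence of 13 should effect 1,4-dehydrochlorination to vinylketene 14 at a temperature the siloxyalkyne tolerates. The fallback rejoins the route at 14 and so, through 15–17, at phenol 18.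

2. Step 14. Magnesium may be sequestered by the 3-hydroxy-4-keto unit and the catechol so that the O5 methyl group is not activated, and forcing the reaction may bring on cyclisation of the C6 prenyl group onto a neighbouring oxygen.
 Fallback: remove the methyl group early by a nucleophilic mechanism and carry O5 as a MOM ether. The fallback sets out from 20. NaSEt in DMF at 80–90 °C should cleave the methyl ether ortho to the formyl group by SN2 attack at carbon, giving 2-hydroxy-6-(methoxymethoxy)-3,5-bis(3-methylbut-2-en-1-yl)-4-[(triisopropylsilyl)oxy]benzaldehyde F5. NaH and MOMCl should give 2,6-bis(methoxymethoxy)-3,5-bis(3-methylbut-2-en-1-yl)-4-[(triisopropylsilyl)oxy]benzaldehyde F6. Aldol addition of enolate 25 should give 3-{2,6-bis(methoxymethoxy)-3,5-bis(3-methylbut-2-en-1-yl)-4-[(triisopropylsilyl)oxy]phenyl}-1-[3,4-bis(methoxymethoxy)phenyl]-3-hydroxy-2-(methoxymethoxy)propan-1-one F7. Dess–Martin oxidation should give 1-{2,6-bis(methoxymethoxy)-3,5-bis(3-methylbut-2-en-1-yl)-4-[(triisopropylsilyl)oxy]phenyl}-3-[3,4-bis(methoxymethoxy)phenyl]-2-(methoxymethoxy)propane-1,3-dione F8. HCl in MeOH should then remove all five MOM groups and close ring C through 1-{2,6-dihydroxy-3,5-bis(3-methylbut-2-en-1-yl)-4-[(triisopropylsilyl)oxy]phenyl}-3-(3,4-dihydroxyphenyl)-2-hydroxypropane-1,3-dione F9 and 2-(3,4-dihydroxyphenyl)-2,3,5-trihydroxy-6,8-bis(3-methylbut-2-en-1-yl)-7-[(triisopropylsilyl)oxy]chroman-4-one F10. The fallback comes back to the route at 31.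

3. Step 5. LiCHBr2 may deprotonate the doubly activated α-position of the β,γ-unsaturated ester instead of adding to the carbonyl, leading to enolisation and migration of the alkene into conjugation.
 Fallback: make the ynolate by oxidising an acetylide. The fallback sets out from 2. CuCl-catalysed coupling with ethynylmagnesium bromide in THF should give 5-methylhex-4-en-1-yne F11. n-BuLi at −78 °C should give (5-methylhex-4-en-1-yn-1-yl)lithium F12, and lithium tert-butyl peroxide (from t-BuOOH and LiN(SiMe3)2) should oxidise F12 to ynolate 12. Silylation with i-Pr3SiOTf returns the route to 13.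

**Further compounds**

F1 | step 6 | methyl 2-acetyl-5-methylhex-4-enoate (racemic) | COC(=O)C(CC=C(C)C)C(C)=O
F2 | step 6 | methyl 3-methoxy-2-(3-methylbut-2-en-1-yl)but-2-enoate (E/Z mixture) | COC(=O)C(CC=C(C)C)=C(C)OC
F3 | step 6 | 3-methoxy-2-(3-methylbut-2-en-1-yl)but-2-enoic acid | OC(=O)C(CC=C(C)C)=C(C)OC
F4 | step 6 | 3-methoxy-2-(3-methylbut-2-en-1-yl)but-2-enoyl chloride | ClC(=O)C(CC=C(C)C)=C(C)OC
F5 | step 14 | 2-hydroxy-6-(methoxymethoxy)-3,5-bis(3-methylbut-2-en-1-yl)-4-[(triisopropylsilyl)oxy]benzaldehyde | COCOc1c(CC=C(C)C)c(O[Si](C(C)C)(C(C)C)C(C)C)c(CC=C(C)C)c(O)c1C=O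
F6 | step 14 | 2,6-bis(methoxymethoxy)-3,5-bis(3-methylbut-2-en-1-yl)-4-[(triisopropylsilyl)oxy]benzaldehyde | COCOc1c(CC=C(C)C)c(O[Si](C(C)C)(C(C)C)C(C)C)c(CC=C(C)C)c(OCOC)c1C=O
F7 | step 14 | 3-{2,6-bis(methoxymethoxy)-3,5-bis(3-methylbut-2-en-1-yl)-4-[(triisopropylsilyl)oxy]phenyl}-1-[3,4-bis(methoxymethoxy)phenyl]-3-hydroxy-2-(methoxymethoxy)propan-1-one (racemic diastereomers) | COCOc1c(CC=C(C)C)c(O[Si](C(C)C)(C(C)C)C(C)C)c(CC=C(C)C)c(OCOC)c1C(O)C(OCOC)C(=O)c1ccc(OCOC)c(OCOC)c1
F8 | step 14 | 1-{2,6-bis(methoxymethoxy)-3,5-bis(3-methylbut-2-en-1-yl)-4-[(triisopropylsilyl)oxy]phenyl}-3-[3,4-bis(methoxymethoxy)phenyl]-2-(methoxymethoxy)propane-1,3-dione (racemic) | COCOc1c(CC=C(C)C)c(O[Si](C(C)C)(C(C)C)C(C)C)c(CC=C(C)C)c(OCOC)c1C(=O)C(OCOC)C(=O)c1ccc(OCOC)c(OCOC)c1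
F9 | step 14 | 1-{2,6-dihydroxy-3,5-bis(3-methylbut-2-en-1-yl)-4-[(triisopropylsilyl)oxy]phenyl}-3-(3,4-dihydroxyphenyl)-2-hydroxypropane-1,3-dione (racemic) | Oc1c(CC=C(C)C)c(O[Si](C(C)C)(C(C)C)C(C)C)c(CC=C(C)C)c(O)c1C(=O)C(O)C(=O)c1ccc(O)c(O)c1
F10 | step 14 | 2-(3,4-dihydroxyphenyl)-2,3,5-trihydroxy-6,8-bis(3-methylbut-2-en-1-yl)-7-[(triisopropylsilyl)oxy]chroman-4-one (racemic diastereomers) | Oc1c(CC=C(C)C)c(O[Si](C(C)C)(C(C)C)C(C)C)c(CC=C(C)C)c2OC(O)(c3ccc(O)c(O)c3)C(O)C(=O)c12
F11 | step 5 | 5-methylhex-4-en-1-yne | C#CCC=C(C)C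
F12 | step 5 | (5-methylhex-4-en-1-yn-1-yl)lithium | [Li]C#CCC=C(C)C
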